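The route rests on cutting the O4–C3 bond of the dioxane ring. C3 carries both O4 and the CH2OH carbon, so a terminal epoxide spanning C3 and that carbon is its natural precursor. When the ring A phenoxide oxygen O4 (ortho to the methoxy group) opens this epoxide at C3, one operation forms the O4–C3 bond, closes the dioxane ring, liberates the primary alcohol and sets C3 (R) by inversion, cis to the ring B aryl on C2. The precursor is a threo aryloxy epoxide: O1 of ring A is already bound to the benzylic C2 (S) bearing bis-MOM-protected ring B, with a free ring A phenol para to a formyl group.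

Key step: step 11

Remark: all names use one locant set for the dioxane (O1, C2 bearing ring B, C3 bearing CH2OH, O4, OMe at C5, side chain at C7 of ring A); the target is the cis (2S,3R) isomer, and 1, 3, 16 and all reagents are taken as commercial.

**Step 1**
Reactants: 1 5-hydroxyvanillin (3,4-dihydroxy-5-methoxybenzaldehyde)
Product: 2 3-methoxy-4,5-bis(methoxymethoxy)benzaldehyde
Conditions: MOMCl, iPr2NEt, CH2Cl2, 0 °C to rt
Reagents that add atoms: chloromethyl methyl ether (MOMCl), COCCl
Why: Williamson-type O-alkylation of both phenols under amine base gives the bis-acetal, which masks the ring B catechol against base and later blocks quinone methide chemistry at the benzylic ether.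

**Step 2**
Reactants: 2 3-methoxy-4,5-bis(methoxymethoxy)benzaldehyde; 3 triethyl phosphonoacetate
Product: 4 ethyl (E)-3-[3-methoxy-4,5-bis(methoxymethoxy)phenyl]prop-2-enoate
Conditions: NaH, THF, 0 °C to rt
Reagents that add atoms: none
Why: Horner–Wadsworth–Emmons olefination of an aromatic aldehyde with a stabilised phosphonate anion should give the (E)-cinnamate.

**Step 3**
Reactants: 4 ethyl (E)-3-[3-methoxy-4,5-bis(methoxymethoxy)phenyl]prop-2-enoate
Product: 6 (E)-3-[3-methoxy-4,5-bis(methoxymethoxy)phenyl]prop-2-en-1-ol, via enal 5 (not isolated)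
Conditions: iBu2AlH, CH2Cl2, −78 to 0 °C; aq. potassium sodium tartrate
Reagents that add atoms: none
Why: iBu2AlH reduces the conjugated ester by 1,2-hydride delivery through the enal to the allylic alcohol without touching the alkene or the MOM acetals.

**Step 4**
Reactants: 6 (E)-3-[3-methoxy-4,5-bis(methoxymethoxy)phenyl]prop-2-en-1-ol
Product: 7 [(2R,3R)-3-[3-methoxy-4,5-bis(methoxymethoxy)phenyl]oxiran-2-yl]methanol
Conditions: Ti(OiPr)4 (10 mol %), D-(−)-diisopropyl tartrate (12 mol %), tBuOOH (in decane), 4 Å molecular sieves, CH2Cl2, −20 °C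
Reagents that add atoms: tert-butyl hydroperoxide, CC(C)(C)OO
Why: Sharpless asymmetric epoxidation, in which the Ti(OiPr)4–tartrate complex binds the allylic alcohol and the hydroperoxide; the D-(−)-tartrate should direct oxygen to the alkene face that gives the trans (2R,3R) epoxy alcohol, setting both stereocentres by reagent control.

**Step 5**
Reactants: 1 5-hydroxyvanillin
Product: 8 4-(allyloxy)-3-hydroxy-5-methoxybenzaldehyde
Conditions: allyl bromide (1.05 equiv), NaHCO3, DMF, 40 °C
Reagents that add atoms: allyl bromide, C=CCBr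
Why: Chemoselective Williamson etherification, since the 4-hydroxyl para to the formyl group is the more acidic phenol and the only one ionised by NaHCO3, so the 3-hydroxyl stays free as the later nucleophile.

**Step 6**
Reactants: 7 [(2R,3R)-3-[3-methoxy-4,5-bis(methoxymethoxy)phenyl]oxiran-2-yl]methanol; 8 4-(allyloxy)-3-hydroxy-5-methoxybenzaldehyde
Product: 9 4-(allyloxy)-3-{[(1S,2R)-2,3-dihydroxy-1-[3-methoxy-4,5-bis(methoxymethoxy)phenyl]propyl]oxy}-5-methoxybenzaldehyde
Conditions: 8 (1.5 equiv), NaOH (1.0 equiv), H2O/1,4-dioxane, 65 °C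
Reagents that add atoms: none
Why: SN2 opening of the 2,3-epoxy alcohol by the phenoxide of 8 should occur at the benzylic carbon (activated by ring B, while the neighbouring carbon is deactivated by CH2OH) with inversion, giving the erythro aryloxy diol and fixing the future C2 as (S); base-mediated phenol opening of 3-arylglycidols is the model.

**Step 7**
Reactants: 9 the erythro aryloxy diol
Product: 10 4-(allyloxy)-3-{[(1S,2R)-3-[(tert-butyldimethylsilyl)oxy]-2-hydroxy-1-[3-methoxy-4,5-bis(methoxymethoxy)phenyl]propyl]oxy}-5-methoxybenzaldehyde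
Conditions: tBuMe2SiCl (1.05 equiv), imidazole, CH2Cl2, 0 °C
Reagents that add atoms: tert-butyldimethylsilyl chloride, CC(C)(C)[Si](C)(C)Cl
Why: Sterically controlled silylation, the primary hydroxyl reacting far faster with the bulky silyl chloride than the secondary one next to the diaryl-substituted carbon.

**Step 8**
Reactants: 10 the primary silyl ether
Product: 11 (1S,2R)-1-[2-(allyloxy)-5-formyl-3-methoxyphenoxy]-3-[(tert-butyldimethylsilyl)oxy]-1-[3-methoxy-4,5-bis(methoxymethoxy)phenyl]propan-2-yl methanesulfonate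
Conditions: MsCl, Et3N, CH2Cl2, 0 °C
Reagents that add atoms: methanesulfonyl chloride, CS(=O)(=O)Cl
Why: Sulfonylation of the remaining secondary alcohol turns it into a leaving group with retention at carbon.

**Step 9**
Reactants: 11 the silyloxy mesylate
Product: 13 4-(allyloxy)-3-methoxy-5-{(S)-[3-methoxy-4,5-bis(methoxymethoxy)phenyl][(2S)-oxiran-2-yl]methoxy}benzaldehyde, via hydroxy mesylate 12 (not isolated)
Conditions: Bu4NF, THF, 0 °C to rt
Reagents that add atoms: none
Why: Fluoride cleaves the primary silyl ether and the resulting alkoxide displaces the vicinal mesylate in an intramolecular Williamson (3-exo-tet) SN2 reaction with inversion, converting the erythro (2R) mesylate into the threo (2S) terminal epoxide.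

**Step 10**
Reactants: 13 the allyl-protected threo epoxide
Product: 14 4-hydroxy-3-methoxy-5-{(S)-[3-methoxy-4,5-bis(methoxymethoxy)phenyl][(2S)-oxiran-2-yl]methoxy}benzaldehyde
Conditions: Pd(PPh3)4 (5 mol %), N-methylaniline, THF, rt
Reagents that add atoms: none
Why: Tsuji–Trost-type deallylation, in which zerovalent palladium ionises the aryl allyl ether to a π-allyl complex and N-methylaniline captures the allyl group under neutral conditions that should spare epoxide, aldehyde and MOM ethers.

**Step 11**
Reactants: 14 the threo aryloxy epoxide with free ring A phenol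
Product: 15 (2S,3R)-3-(hydroxymethyl)-5-methoxy-2-[3-methoxy-4,5-bis(methoxymethoxy)phenyl]-2,3-dihydro-1,4-benzodioxine-7-carbaldehyde (cis)
Conditions: K2CO3 (0.5 equiv), DMF (0.02 M), 50 °C
Reagents that add atoms: none
Why: K2CO3 generates the ring A phenoxide O4, which attacks C3 of the terminal epoxide from the side opposite the C3–O bond in an SN2 opening, so the epoxide oxygen becomes the primary alkoxide and then CH2OH. The closest known reaction is the base-mediated cyclisation of aryl glycidyl ethers carrying an ortho phenol to 2-hydroxymethyl-1,4-benzodioxanes. The dioxane ring closes in the 6-exo-tet mode. C3 is the only new stereocentre and is under substrate control: inversion of the (S) epoxide carbon gives (3R), and because the C2 aryl ether and the epoxide oxygen are threo, the ring should emerge cis with C2 (S) untouched. The step needs regioselectivity for C3 over the CH2 terminus, which rests on the kinetic preference for six-membered exo closure over the 7-endo alternative, while high dilution suppresses intermolecular opening. The para formyl group makes the phenol acidic enough for K2CO3 yet leaves the phenoxide nucleophilic, and the bis-MOM ether on ring B prevents quinone methide formation under base.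

**Step 12**
Reactants: 15 the cis-benzodioxane aldehyde; 16 methyl (triphenylphosphoranylidene)acetate
Product: 17 methyl (E)-3-[(2S,3R)-3-(hydroxymethyl)-5-methoxy-2-[3-methoxy-4,5-bis(methoxymethoxy)phenyl]-2,3-dihydro-1,4-benzodioxin-7-yl]prop-2-enoate
Conditions: toluene, 80 °C
Reagents that add atoms: none
Why: Wittig olefination of an aromatic aldehyde with a stabilised ylide is (E)-selective and needs no added base, so the free primary alcohol and the cis-dioxane should be untouched.

**Step 13**
Reactants: 17 the bis-MOM acrylate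
Product: 18 methyl (E)-3-[(2S,3R)-2-(3,4-dihydroxy-5-methoxyphenyl)-3-(hydroxymethyl)-5-methoxy-2,3-dihydro-1,4-benzodioxin-7-yl]prop-2-enoate
Conditions: HCl (1.25 M in MeOH), THF, rt
Reagents that add atoms: none
Why: Acid-catalysed acetal exchange with methanol removes both aryl MOM ethers while the side chain is still the acid-stable acrylate (the methyl ester avoids ester scrambling), under mild conditions chosen to avoid ionising the benzylic C2–O1 bond.

**Step 14**
Reactants: 18 the catechol acrylate
Product: 20 (E)-3-[(2S,3R)-2-(3,4-dihydroxy-5-methoxyphenyl)-3-(hydroxymethyl)-5-methoxy-2,3-dihydro-1,4-benzodioxin-7-yl]prop-2-en-1-ol, via enal 19 (not isolated)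
Conditions: iBu2AlH (7 equiv), THF, −78 to −20 °C; aq. citric acid
Reagents that add atoms: none
Why: Excess iBu2AlH first converts the three hydroxyl groups into aluminium alkoxides and then reduces the conjugated ester by 1,2-hydride delivery via the enal to the (E)-allylic alcohol, and the mildly acidic work-up avoids the free phenoxide that could open the dioxane through a quinone methide.

**Compound list**

1 | 5-hydroxyvanillin (3,4-dihydroxy-5-methoxybenzaldehyde) | O=Cc1cc(O)c(O)c(OC)c1 | starting material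
2 | 3-methoxy-4,5-bis(methoxymethoxy)benzaldehyde | O=Cc1cc(OC)c(OCOC)c(OCOC)c1 | intermediate
3 | triethyl phosphonoacetate | CCOC(=O)CP(=O)(OCC)OCC | starting material
4 | ethyl (E)-3-[3-methoxy-4,5-bis(methoxymethoxy)phenyl]prop-2-enoate | CCOC(=O)/C=C/c1cc(OC)c(OCOC)c(OCOC)c1 | intermediate
5 | (E)-3-[3-methoxy-4,5-bis(methoxymethoxy)phenyl]prop-2-enal | O=C/C=C/c1cc(OC)c(OCOC)c(OCOC)c1 | intermediate (not isolated)
6 | (E)-3-[3-methoxy-4,5-bis(methoxymethoxy)phenyl]prop-2-en-1-ol | OC/C=C/c1cc(OC)c(OCOC)c(OCOC)c1 | intermediate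
7 | [(2R,3R)-3-[3-methoxy-4,5-bis(methoxymethoxy)phenyl]oxiran-2-yl]methanol | OC[C@H]1O[C@@H]1c1cc(OC)c(OCOC)c(OCOC)c1 | intermediate
8 | 4-(allyloxy)-3-hydroxy-5-methoxybenzaldehyde | O=Cc1cc(O)c(OCC=C)c(OC)c1 | intermediate
9 | 4-(allyloxy)-3-{[(1S,2R)-2,3-dihydroxy-1-[3-methoxy-4,5-bis(methoxymethoxy)phenyl]propyl]oxy}-5-methoxybenzaldehyde | COc1cc([C@H](Oc2cc(C=O)cc(OC)c2OCC=C)[C@H](O)CO)cc(OCOC)c1OCOC | intermediate
10 | 4-(allyloxy)-3-{[(1S,2R)-3-[(tert-butyldimethylsilyl)oxy]-2-hydroxy-1-[3-methoxy-4,5-bis(methoxymethoxy)phenyl]propyl]oxy}-5-methoxybenzaldehyde | COc1cc([C@H](Oc2cc(C=O)cc(OC)c2OCC=C)[C@H](O)CO[Si](C)(C)C(C)(C)C)cc(OCOC)c1OCOC | intermediate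
11 | (1S,2R)-1-[2-(allyloxy)-5-formyl-3-methoxyphenoxy]-3-[(tert-butyldimethylsilyl)oxy]-1-[3-methoxy-4,5-bis(methoxymethoxy)phenyl]propan-2-yl methanesulfonate | COc1cc([C@H](Oc2cc(C=O)cc(OC)c2OCC=C)[C@H](OS(C)(=O)=O)CO[Si](C)(C)C(C)(C)C)cc(OCOC)c1OCOC | intermediate
12 | (1S,2R)-1-[2-(allyloxy)-5-formyl-3-methoxyphenoxy]-3-hydroxy-1-[3-methoxy-4,5-bis(methoxymethoxy)phenyl]propan-2-yl methanesulfonate (formed as its alkoxide) | COc1cc([C@H](Oc2cc(C=O)cc(OC)c2OCC=C)[C@H](OS(C)(=O)=O)CO)cc(OCOC)c1OCOC | intermediate (not isolated)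
13 | 4-(allyloxy)-3-methoxy-5-{(S)-[3-methoxy-4,5-bis(methoxymethoxy)phenyl][(2S)-oxiran-2-yl]methoxy}benzaldehyde | COc1cc([C@H](Oc2cc(C=O)cc(OC)c2OCC=C)[C@@H]2CO2)cc(OCOC)c1OCOC | intermediate
14 | 4-hydroxy-3-methoxy-5-{(S)-[3-methoxy-4,5-bis(methoxymethoxy)phenyl][(2S)-oxiran-2-yl]methoxy}benzaldehyde | COc1cc([C@H](Oc2cc(C=O)cc(OC)c2O)[C@@H]2CO2)cc(OCOC)c1OCOC | intermediate
15 | (2S,3R)-3-(hydroxymethyl)-5-methoxy-2-[3-methoxy-4,5-bis(methoxymethoxy)phenyl]-2,3-dihydro-1,4-benzodioxine-7-carbaldehyde | COc1cc([C@@H]2Oc3cc(C=O)cc(OC)c3O[C@@H]2CO)cc(OCOC)c1OCOC | intermediate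
16 | methyl (triphenylphosphoranylidene)acetate | COC(=O)C=P(c1ccccc1)(c1ccccc1)c1ccccc1 | starting material
17 | methyl (E)-3-[(2S,3R)-3-(hydroxymethyl)-5-methoxy-2-[3-methoxy-4,5-bis(methoxymethoxy)phenyl]-2,3-dihydro-1,4-benzodioxin-7-yl]prop-2-enoate | COc1cc([C@@H]2Oc3cc(/C=C/C(=O)OC)cc(OC)c3O[C@@H]2CO)cc(OCOC)c1OCOC | intermediate
18 | methyl (E)-3-[(2S,3R)-2-(3,4-dihydroxy-5-methoxyphenyl)-3-(hydroxymethyl)-5-methoxy-2,3-dihydro-1,4-benzodioxin-7-yl]prop-2-enoate | COc1cc([C@@H]2Oc3cc(/C=C/C(=O)OC)cc(OC)c3O[C@@H]2CO)cc(O)c1O | intermediate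
19 | (E)-3-[(2S,3R)-2-(3,4-dihydroxy-5-methoxyphenyl)-3-(hydroxymethyl)-5-methoxy-2,3-dihydro-1,4-benzodioxin-7-yl]prop-2-enal | COc1cc([C@@H]2Oc3cc(/C=C/C=O)cc(OC)c3O[C@@H]2CO)cc(O)c1O | intermediate (not isolated)
20 | (E)-3-[(2S,3R)-2-(3,4-dihydroxy-5-methoxyphenyl)-3-(hydroxymethyl)-5-methoxy-2,3-dihydro-1,4-benzodioxin-7-yl]prop-2-en-1-ol | COc1cc([C@@H]2Oc3cc(/C=C/CO)cc(OC)c3O[C@@H]2CO)cc(O)c1O | target

Total step count: 14. Longest linear sequence: 13 steps (steps 1–4 and 6–14, from 1 to 20); step 5 is the only branch.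

**Steps most likely to fail**

Step 6. Payne rearrangement of the free epoxy alcohol followed by phenoxide attack at the primary carbon, together with hydrolytic opening of the electron-rich epoxide in the aqueous medium, may erode regioselectivity and conversion. The fallback sets out from 7 and removes the free hydroxyl before the opening. Silylation (tBuMe2SiCl, imidazole, CH2Cl2) should give tert-butyl{[(2R,3R)-3-[3-methoxy-4,5-bis(methoxymethoxy)phenyl]oxiran-2-yl]methoxy}dimethylsilane F1, which cannot undergo the Payne shift. Opening of this compound with phenol 8 under anhydrous conditions (Cs2CO3, DMF, 70 °C) by benzylic SN2 attack with inversion should deliver the silyl ether 10 directly. The fallback thus returns to the route at 10 and bypasses 9.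

Step 11. Attack of the phenoxide at the unhindered CH2 terminus (7-endo) or slow closure at the hindered C3 with intermolecular opening may compete with the 6-exo ring closure. The fallback sets out from 13 and replaces the epoxide opening by displacement at a carbon that is the only electrophilic site. Opening of the epoxide at its terminal carbon with pivalate (pivalic acid, Cs2CO3, DMF, 80 °C) should give (2S,3S)-3-[2-(allyloxy)-5-formyl-3-methoxyphenoxy]-2-hydroxy-3-[3-methoxy-4,5-bis(methoxymethoxy)phenyl]propyl pivalate F2. Deallylation as in step 10 (Pd(PPh3)4, N-methylaniline) should give (2S,3S)-3-(5-formyl-2-hydroxy-3-methoxyphenoxy)-2-hydroxy-3-[3-methoxy-4,5-bis(methoxymethoxy)phenyl]propyl pivalate F3. Intramolecular Mitsunobu etherification (PPh3, DIAD, THF, 0 °C) should then form the same O4–C3 bond with inversion of the threo secondary alcohol, giving the cis compound [(2S,3R)-7-formyl-5-methoxy-2-[3-methoxy-4,5-bis(methoxymethoxy)phenyl]-2,3-dihydro-1,4-benzodioxin-3-yl]methyl pivalate F4. Methanolysis (NaOMe, MeOH, rt) returns to the route at 15.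

Step 13. Once the para hydroxyl of ring B is free, acid may ionise the benzylic C2–O1 bond, leading to cis-to-trans equilibration or methanolysis of the dioxane. The fallback sets out from 17 and reverses the order of the last two operations. Reduction first (iBu2AlH, CH2Cl2, −78 °C) should give (E)-3-[(2S,3R)-3-(hydroxymethyl)-5-methoxy-2-[3-methoxy-4,5-bis(methoxymethoxy)phenyl]-2,3-dihydro-1,4-benzodioxin-7-yl]prop-2-en-1-ol F5. Its aryl MOM ethers are then cleaved without protic acid (Me3SiOTf, 2,2′-bipyridyl, CH2Cl2, 0 °C; then H2O), a protocol that converts aromatic MOM ethers into silyl ethers hydrolysed at work-up while the alcohols are transiently silylated. This arrives at the target 20 and bypasses 18.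

**Further compounds**

F1 | step 6 | tert-butyl{[(2R,3R)-3-[3-methoxy-4,5-bis(methoxymethoxy)phenyl]oxiran-2-yl]methoxy}dimethylsilane | CC(C)(C)[Si](C)(C)OC[C@H]1O[C@@H]1c1cc(OC)c(OCOC)c(OCOC)c1
F2 | step 11 | (2S,3S)-3-[2-(allyloxy)-5-formyl-3-methoxyphenoxy]-2-hydroxy-3-[3-methoxy-4,5-bis(methoxymethoxy)phenyl]propyl pivalate | COc1cc([C@H](Oc2cc(C=O)cc(OC)c2OCC=C)[C@@H](O)COC(=O)C(C)(C)C)cc(OCOC)c1OCOC
F3 | step 11 | (2S,3S)-3-(5-formyl-2-hydroxy-3-methoxyphenoxy)-2-hydroxy-3-[3-methoxy-4,5-bis(methoxymethoxy)phenyl]propyl pivalate | COc1cc([C@H](Oc2cc(C=O)cc(OC)c2O)[C@@H](O)COC(=O)C(C)(C)C)cc(OCOC)c1OCOC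
F4 | step 11 | [(2S,3R)-7-formyl-5-methoxy-2-[3-methoxy-4,5-bis(methoxymethoxy)phenyl]-2,3-dihydro-1,4-benzodioxin-3-yl]methyl pivalate | COc1cc([C@@H]2Oc3cc(C=O)cc(OC)c3O[C@@H]2COC(=O)C(C)(C)C)cc(OCOC)c1OCOC
F5 | step 13 | (E)-3-[(2S,3R)-3-(hydroxymethyl)-5-methoxy-2-[3-methoxy-4,5-bis(methoxymethoxy)phenyl]-2,3-dihydro-1,4-benzodioxin-7-yl]prop-2-en-1-ol | COc1cc([C@@H]2Oc3cc(/C=C/CO)cc(OC)c3O[C@@H]2CO)cc(OCOC)c1OCOC
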